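**Plan**
- Retrosynthetic cuts, in order: the two O–CH3 bonds at C5 and C8; the O1–C8a bond of the pyranone; the two O–benzyl bonds; the C2–C3 bond of the 1,3-diketone; the aryl–CO2Me bond of ring B and the aryl–acetyl bond of ring A.
- Enabling feature: ring A carries oxygens at C5 and C8 para to each other, so it is a hidden hydroquinone. In its quinone form C8a lies β to both the C5 and the C4 carbonyl and becomes electrophilic toward the enol oxygen destined to be O1.
- Forward: the ring A acetophenone (from methoxyhydroquinone) and the ring B ester (from 1,2,3,4-tetramethoxybenzene) are joined by Claisen condensation to an open 1,3-diketone. Ring C then closes by anodic oxidation and oxa-Michael addition, and double O-methylation finishes the synthesis.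
- Stereochemistry: the target, 5,7,8,2',3',4',5'-heptamethoxyflavone, has no stereocenter, so none has to be set.

Key step: step 6

Remark: flavone numbering (O1, C2, C3, C4, C4a, C5 to C8, C8a; ring B primed) is used for all intermediates, also before ring C exists. Compounds 1 and 4 are taken as purchasable.

Step 1
Reactants: 1 methoxyhydroquinone
Product: 2 1-(2,5-dihydroxy-4-methoxyphenyl)ethanone
Conditions: AcOH, BF3·OEt2, 90 °C; then H2O
Reagents that add atoms: acetic acid, CC(=O)O
Why: Friedel–Crafts (Fries-type) C-acetylation should take place at the ring position ortho to a hydroxyl and para to the methoxyl, the only site activated by two donors without being flanked by two substituents, and the product is stabilised as a chelated ortho-hydroxy ketone.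

Step 2
Reactants: 2 1-(2,5-dihydroxy-4-methoxyphenyl)ethanone
Product: 3 1-[2,5-bis(benzyloxy)-4-methoxyphenyl]ethanone
Conditions: BnBr, K2CO3, DMF, 70 °C, Ar
Reagents that add atoms: benzyl bromide, BrCc1ccccc1
Why: Williamson etherification of both phenols in warm DMF is forcing enough to alkylate the hydroxyl hydrogen-bonded to the acetyl group, while K2CO3 is too weak to enolise the ketone for C-benzylation.

Step 3
Reactants: 4 1,2,3,4-tetramethoxybenzene
Product: 6 methyl 2,3,4,5-tetramethoxybenzoate, via 2,3,4,5-tetramethoxyphenyllithium 5 (not isolated)
Conditions: n-BuLi, TMEDA, THF, 0 °C; then inverse addition to ClCO2Me (excess), THF, −78 °C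
Reagents that add atoms: methyl chloroformate, COC(=O)Cl
Why: Directed ortho-metalation can only occur next to a methoxy group at one of the two symmetry-equivalent free positions, and acylation of the aryllithium by inverse addition into excess chloroformate should stop at the ester.

Step 4
Reactants: 3 1-[2,5-bis(benzyloxy)-4-methoxyphenyl]ethanone; 6 methyl 2,3,4,5-tetramethoxybenzoate
Product: 7 1-[2,5-bis(benzyloxy)-4-methoxyphenyl]-3-(2,3,4,5-tetramethoxyphenyl)propane-1,3-dione
Conditions: NaH, THF, reflux; then 1 M HCl
Reagents that add atoms: none
Why: Crossed Claisen condensation between the methyl ketone enolate and a non-enolisable ester forms the C2–C3 bond and is driven forward by irreversible deprotonation of the 1,3-diketone.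

Step 5
Reactants: 7 1-[2,5-bis(benzyloxy)-4-methoxyphenyl]-3-(2,3,4,5-tetramethoxyphenyl)propane-1,3-dione
Product: 8 1-(2,5-dihydroxy-4-methoxyphenyl)-3-(2,3,4,5-tetramethoxyphenyl)propane-1,3-dione
Conditions: H2 (1 atm), Pd/C (10 wt% Pd), EtOAc, 23 °C
Reagents that add atoms: none
Why: Catalytic hydrogenolysis of the two benzyl aryl ethers runs under neutral conditions, which leaves the enolised diketone, the methoxy groups and both arenes untouched and avoids the acid that would cause cyclodehydration through the ortho hydroxyl.

Step 6
Reactants: 8 1-(2,5-dihydroxy-4-methoxyphenyl)-3-(2,3,4,5-tetramethoxyphenyl)propane-1,3-dione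
Product: 10 5,8-dihydroxy-7-methoxy-2-(2,3,4,5-tetramethoxyphenyl)-4H-chromen-4-one, via acylquinone 9 (not isolated)
Conditions: undivided cell, graphite anode, Pt cathode, controlled potential at the hydroquinone wave (expected near +0.4 V vs Ag/AgCl), about 2 F/mol, NaOAc/AcOH buffer (pH 6)–MeCN 1:1, 5 mM, 20 °C, N2; then aq. Na2S2O4 wash
Reagents that add atoms: none
Why: Proposed new method: at the graphite anode the hydroquinone of 8 should lose two electrons and two protons at a potential far below that of the tetramethoxyphenyl ring to give acylquinone 9, whose ring carbon next to the acyl group (the future C8a) is β to both the C5 quinone carbonyl and the C4 ketone; the chelated cis-enol oxygen on C2 should add there to form O1–C8a, and enolisation of the adduct restores the arene as hydroquinone 10 while the cathode discharges the protons as H2. The closest known reaction type is the anodic oxidation of hydroquinones and catechols in buffered aqueous MeCN with in-situ capture of the quinone by 1,3-dicarbonyl nucleophiles, together with the known preference of 2-acylbenzoquinones to accept nucleophiles at the carbon adjacent to the acyl group; new here is the intramolecular capture by an enol oxygen to give a chromone. Ring C closes in a 6-endo-trig oxa-Michael mode, and no stereocenter is formed. Chemoselective oxidation is secured by potential control, since neither the tetramethoxyarene nor any cyclic hemiketal form of 8 is oxidised at the hydroquinone wave, and the hemiketal reopens to feed the reaction. Regioselectivity is secured by the substrate: the tether lets the enol oxygen reach only C8a through a six-membered ring, C6 and C7 are deactivated by the vinylogous-ester methoxyl, and the C5 oxygen is tied up as a quinone carbonyl in 9 so that closure through it is impossible. High dilution disfavours intermolecular C-attack of one diketone on another molecule of 9, the charge is held near 2 F/mol, and the Na2S2O4 wash would reverse any over-oxidation of 10.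

Step 7
Reactants: 10 5,8-dihydroxy-7-methoxy-2-(2,3,4,5-tetramethoxyphenyl)-4H-chromen-4-one
Product: 11 5,7,8-trimethoxy-2-(2,3,4,5-tetramethoxyphenyl)-4H-chromen-4-one
Conditions: Me2SO4 (excess), K2CO3, acetone, reflux, Ar
Reagents that add atoms: dimethyl sulfate, COS(=O)(=O)OC
Why: Williamson-type O-methylation of both phenols: the C8 hydroxyl reacts readily and the C5 hydroxyl, although hydrogen-bonded to the C4 carbonyl, should be alkylated by excess Me2SO4 on prolonged reflux, while the inert atmosphere keeps the hydroquinone dianion from aerial oxidation.

**Compound list**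
1 | methoxyhydroquinone (2-methoxybenzene-1,4-diol) | COc1cc(O)ccc1O | starting material
2 | 1-(2,5-dihydroxy-4-methoxyphenyl)ethanone | CC(=O)c1cc(O)c(OC)cc1O | intermediate
3 | 1-[2,5-bis(benzyloxy)-4-methoxyphenyl]ethanone | CC(=O)c1cc(OCc2ccccc2)c(OC)cc1OCc1ccccc1 | intermediate
4 | 1,2,3,4-tetramethoxybenzene | COc1ccc(OC)c(OC)c1OC | starting material
5 | 2,3,4,5-tetramethoxyphenyllithium (formed in the flask) | [Li]c1cc(OC)c(OC)c(OC)c1OC | intermediate
6 | methyl 2,3,4,5-tetramethoxybenzoate | COC(=O)c1cc(OC)c(OC)c(OC)c1OC | intermediate
7 | 1-[2,5-bis(benzyloxy)-4-methoxyphenyl]-3-(2,3,4,5-tetramethoxyphenyl)propane-1,3-dione | COc1cc(OCc2ccccc2)c(C(=O)CC(=O)c2cc(OC)c(OC)c(OC)c2OC)cc1OCc1ccccc1 | intermediate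
8 | 1-(2,5-dihydroxy-4-methoxyphenyl)-3-(2,3,4,5-tetramethoxyphenyl)propane-1,3-dione | COc1cc(O)c(C(=O)CC(=O)c2cc(OC)c(OC)c(OC)c2OC)cc1O | intermediate
9 | acylquinone: 2-methoxy-5-[3-oxo-3-(2,3,4,5-tetramethoxyphenyl)propanoyl]cyclohexa-2,5-diene-1,4-dione (formed in the flask) | COC1=CC(=O)C(C(=O)CC(=O)c2cc(OC)c(OC)c(OC)c2OC)=CC1=O | intermediate
10 | 5,8-dihydroxy-7-methoxy-2-(2,3,4,5-tetramethoxyphenyl)-4H-chromen-4-one | COc1cc(O)c2c(=O)cc(-c3cc(OC)c(OC)c(OC)c3OC)oc2c1O | intermediate
11 | 5,7,8-trimethoxy-2-(2,3,4,5-tetramethoxyphenyl)-4H-chromen-4-one | COc1cc(-c2cc(=O)c3c(OC)cc(OC)c(OC)c3o2)c(OC)c(OC)c1OC | target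

**Step count**
Total steps: 7. Longest linear sequence: 6 steps (steps 1, 2, 4, 5, 6, 7 from compound 1).

**Steps most likely to fail**

Step 6 (the unprecedented step). The acylquinone may be consumed by intermolecular Michael addition of the diketone carbon of a second molecule, by hydration, or by over-oxidation and decomposition of the electron-rich product before the enol oxygen closes the ring. The fallback uses known chemistry in which all ring A oxygens are bought and O1 comes from a phenol. It sets out from ester 6, which would be condensed (NaH, THF, reflux, Claisen condensation through the dianion) with purchased 1-(2-hydroxy-3,4,6-trimethoxyphenyl)ethanone (CC(=O)c1c(O)c(OC)c(OC)cc1OC). This should give 1-(2-hydroxy-3,4,6-trimethoxyphenyl)-3-(2,3,4,5-tetramethoxyphenyl)propane-1,3-dione F1. Acid-catalysed cyclodehydration of F1 (catalytic H2SO4, AcOH, 90 °C) through its single free hydroxyl can only give the 5,7,8-trimethoxy pattern. The fallback therefore comes back to the route at target 11 and bypasses steps 4 to 7.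

Step 4. Acyl transfer to the electron-rich, ortho-substituted ester may be too slow, so that self-condensation of the ketone enolate takes over. The fallback replaces acyl substitution by aldol addition and oxidation. It sets out from 4 and 3. Vilsmeier–Haack formylation of 4 (POCl3, DMF) should give 2,3,4,5-tetramethoxybenzaldehyde F2. The lithium enolate of 3 (LiN(SiMe3)2, THF, −78 °C) would add to F2 to give racemic 1-[2,5-bis(benzyloxy)-4-methoxyphenyl]-3-hydroxy-3-(2,3,4,5-tetramethoxyphenyl)propan-1-one F3, quenched cold to avoid dehydration. Oxidation of the secondary alcohol of F3 with Dess–Martin periodinane in CH2Cl2 would deliver diketone 7, where the fallback comes back to the route.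

Step 7. Alkylation of the hydrogen-bonded C5 hydroxyl may stall, and the hydroquinone dianion may be oxidised by adventitious air under basic conditions. The fallback accepts the oxidation instead of fighting it. It sets out from 10, which would be oxidised deliberately (Ag2O, CH2Cl2, 23 °C) to 7-methoxy-2-(2,3,4,5-tetramethoxyphenyl)-4H-chromene-4,5,8-trione F4. One-pot reductive methylation of F4 under phase-transfer conditions (Na2S2O4, then Me2SO4, aqueous KOH, Bu4NBr, THF, Ar) regenerates the hydroquinone dianion in the presence of excess reductant and alkylates both oxygens. The fallback comes back to the route at 11.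

**Further compounds**
F1 | step 6 | 1-(2-hydroxy-3,4,6-trimethoxyphenyl)-3-(2,3,4,5-tetramethoxyphenyl)propane-1,3-dione | COc1cc(OC)c(C(=O)CC(=O)c2cc(OC)c(OC)c(OC)c2OC)c(O)c1OC
F2 | step 4 | 2,3,4,5-tetramethoxybenzaldehyde | O=Cc1cc(OC)c(OC)c(OC)c1OC
F3 | step 4 | racemic 1-[2,5-bis(benzyloxy)-4-methoxyphenyl]-3-hydroxy-3-(2,3,4,5-tetramethoxyphenyl)propan-1-one | COc1cc(OCc2ccccc2)c(C(=O)CC(O)c2cc(OC)c(OC)c(OC)c2OC)cc1OCc1ccccc1
F4 | step 7 | 7-methoxy-2-(2,3,4,5-tetramethoxyphenyl)-4H-chromene-4,5,8-trione | COC1=CC(=O)C2=C(OC(=CC2=O)c2cc(OC)c(OC)c(OC)c2OC)C1=O
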